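**Retrosynthetic overview**
1. Target 5 ⇒ chlorohydrin 3: the tertiary C–Br comes last, by substitution of the tertiary OH with retention (participation of the neighbouring axial Cl).
2. Chlorohydrin 3 ⇒ (−)-α-bisabolol 1 in one flask: ring B (the oxane) by bromonium-induced 6-endo etherification of the prenyl alkene by the tertiary OH, then Cl+/H2O across the ring A alkene.
3. Ring order: ring A (the cyclohexene closed through the bisabolyl cation in the biosynthesis) is taken intact from 1 with both carbon stereocentres; ring B is closed in step 1.
4. The ring A pattern (secondary axial Cl, tertiary axial Br) is the Cl+/Br− sense of addition. BrCl (Br+/Cl−) would put Cl on the tertiary carbon, so the halogens are introduced as Cl+/H2O and then Br−.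

Assumption: commercial (−)-α-bisabolol is the natural (S,S)-enantiomer (levomenol).

**Step 1**
Reactants: 1 (−)-α-bisabolol, (2S)-6-methyl-2-[(1S)-4-methylcyclohex-3-en-1-yl]hept-5-en-2-ol
Product: 3 (1R,2R,4S)-4-[(2S,5R)-5-bromo-2,6,6-trimethyloxan-2-yl]-2-chloro-1-methylcyclohexan-1-ol, via bromo-oxane alkene 2 (not isolated)
Conditions: NBS (1.0 equiv), 1,1,1,3,3,3-hexafluoropropan-2-ol (HFIP), 0 °C; HFIP evaporated; then TCCA (0.45 equiv), acetone/H2O 5:1, 0 °C to rt; aq Na2S2O3
Reagents that add atoms: N-bromosuccinimide (NBS), O=C1CCC(=O)N1Br; trichloroisocyanuric acid (TCCA), O=C1N(Cl)C(=O)N(Cl)C(=O)N1Cl; water, O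
Why: Proposed new method: the one-flask pairing is new, but each half is a known reaction type (bromonium-induced haloetherification, then halohydrin formation). Br+ is captured only at the prenyl alkene, which carries the internal tertiary OH; O attacks the tertiary carbon (Markovnikov, 6-endo) through a chair with Br equatorial and the cyclohexenyl group equatorial (methyl axial), which sets the (R)-CHBr centre trans to the cyclohexenyl group, and the ring A bromonium has no nucleophile in HFIP and reverts. Cl+/H2O then adds anti across the ring A alkene under Markovnikov and Fürst–Plattner (trans-diaxial) control, as in the bromohydrin of limonene, giving Cl axial and trans to the oxanyl group and the tertiary OH axial and cis to it.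

**Step 2**
Reactants: 3 (1R,2R,4S)-4-[(2S,5R)-5-bromo-2,6,6-trimethyloxan-2-yl]-2-chloro-1-methylcyclohexan-1-ol
Product: 5 (3R,6S)-3-bromo-6-[(1S,3R,4R)-4-bromo-3-chloro-4-methylcyclohexyl]-2,2,6-trimethyloxane (target), via trimethylsilyl ether 4 (not isolated)
Conditions: TMSBr (3 equiv), CH2Cl2, −20 °C to rt
Reagents that add atoms: bromotrimethylsilane (TMSBr), C[Si](C)(C)Br
Why: SN1 deoxybromination of a tertiary alcohol with neighbouring-group participation: the tertiary cation is bridged by the anti axial Cl and Br− enters from the opposite face, so OH is replaced with retention to give the trans-diaxial bromochloride, which is also the more stable epimer (methyl equatorial). Any alkene from E1 loss is re-hydrobrominated to the same cation, and the secondary C–Cl, the oxane C–Br and the hindered oxane ether are not ionised at this temperature.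

**Compound list**
1 | (−)-α-bisabolol, (2S)-6-methyl-2-[(1S)-4-methylcyclohex-3-en-1-yl]hept-5-en-2-ol | O[C@](C)([C@H]1CCC(C)=CC1)CCC=C(C)C | starting material
2 | (3R,6S)-3-bromo-2,2,6-trimethyl-6-[(1S)-4-methylcyclohex-3-en-1-yl]oxane (Br equatorial, trans to the cyclohexenyl group) | CC1(C)O[C@](C)([C@H]2CCC(C)=CC2)CC[C@H]1Br | intermediate
3 | (1R,2R,4S)-4-[(2S,5R)-5-bromo-2,6,6-trimethyloxan-2-yl]-2-chloro-1-methylcyclohexan-1-ol (Cl axial and trans to the oxanyl group, OH axial and cis to it) | CC1(C)O[C@](C)([C@H]2CC[C@@](C)(O)[C@H](Cl)C2)CC[C@H]1Br | intermediate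
4 | trimethylsilyl ether of 3, {[(1R,2R,4S)-4-[(2S,5R)-5-bromo-2,6,6-trimethyloxan-2-yl]-2-chloro-1-methylcyclohexyl]oxy}trimethylsilane | CC1(C)O[C@](C)([C@H]2CC[C@@](C)(O[Si](C)(C)C)[C@H](Cl)C2)CC[C@H]1Br | intermediate
5 | (3R,6S)-3-bromo-6-[(1S,3R,4R)-4-bromo-3-chloro-4-methylcyclohexyl]-2,2,6-trimethyloxane (Cl axial, Br axial, trans to each other) | CC1(C)O[C@](C)([C@H]2CC[C@@](C)(Br)[C@H](Cl)C2)CC[C@H]1Br | target

**Total step count:** 2
**Longest linear sequence:** 2 steps

**Steps most likely to fail.** The route has only two steps, so both are ranked, and step 1 is entered twice, once for each of its two events.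

1. Step 1, bromoetherification event. The risks are 5-exo closure to the oxolane, a low ratio at the CHBr centre, and a mixture that is hard to purify after the second event. The fallback sets out from 1 and comes back at 2. Compound 1 is cyclised with Hg(OCOCF3)2 in MeNO2 at −20 °C and the product is exchanged with aqueous KBr to give the organomercury bromide F1. This oxymercuration is Markovnikov and reversible, so it favours the oxane with the C–Hg bond equatorial. Br2 (1.0 equiv) in pyridine at −40 °C in the dark then cleaves the C–Hg bond with retention, faster than the pyridine-complexed bromine adds to the ring A alkene, and gives 2. Compound 2 is purified and taken through the TCCA half of step 1 as a separate operation.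

2. Step 2, deoxybromination. The risks are slow ionisation next to Cl and acid cleavage of the di-tertiary oxane ether. The fallback sets out from 2 (isolated after the NBS half of step 1) and comes back at 5, bringing in Br first and Cl last. Epoxidation of 2 with mCPBA and NaHCO3 in CH2Cl2 gives, after separation from its face isomer, the epoxide F4 with the oxygen trans to the oxanyl group. Cold 48% aqueous HBr (1.1 equiv) in Et2O at −20 °C opens F4 at the tertiary carbon (Markovnikov and trans-diaxial at once) to the bromohydrin F5, with Br tertiary and axial and OH secondary and axial. Ph3P and CCl4 in MeCN then activate the secondary OH; the anti tertiary Br forms a bromonium ion, which chloride opens trans-diaxially at the secondary carbon, so OH is replaced by Cl with retention and 5 results without any ionisation at a tertiary carbinol.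

3. Step 1, chlorohydroxylation event. The risks are attack of Cl+ on the wrong face and ene-type allylic chlorination. The fallback sets out from 2 (isolated) and comes back at 3. NBS in acetone/H2O at 0 °C gives the trans-diaxial bromohydrin F2, since bromonium formation is reversible and funnels to one isomer. K2CO3 in MeOH closes it to the epoxide F3 with the oxygen cis to the oxanyl group. LiCl and AcOH in THF at rt then open F3 by SN2 attack at the secondary carbon, which is also the trans-diaxial mode, and give 3.

**Further compounds**
F1 | step 1 | bromo[(3R,6S)-2,2,6-trimethyl-6-[(1S)-4-methylcyclohex-3-en-1-yl]oxan-3-yl]mercury | CC1(C)O[C@](C)([C@H]2CCC(C)=CC2)CC[C@H]1[Hg]Br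
F2 | step 1 | (1R,2R,4S)-2-bromo-4-[(2S,5R)-5-bromo-2,6,6-trimethyloxan-2-yl]-1-methylcyclohexan-1-ol | CC1(C)O[C@](C)([C@H]2CC[C@@](C)(O)[C@H](Br)C2)CC[C@H]1Br
F3 | step 1 | (1R,4S,6S)-4-[(2S,5R)-5-bromo-2,6,6-trimethyloxan-2-yl]-1-methyl-7-oxabicyclo[4.1.0]heptane | CC1(C)O[C@](C)([C@H]2CC[C@@]3(C)O[C@H]3C2)CC[C@H]1Br
F4 | step 2 | (1S,4S,6R)-4-[(2S,5R)-5-bromo-2,6,6-trimethyloxan-2-yl]-1-methyl-7-oxabicyclo[4.1.0]heptane | CC1(C)O[C@](C)([C@H]2CC[C@]3(C)O[C@@H]3C2)CC[C@H]1Br
F5 | step 2 | (1R,2R,5S)-2-bromo-5-[(2S,5R)-5-bromo-2,6,6-trimethyloxan-2-yl]-2-methylcyclohexan-1-ol | CC1(C)O[C@](C)([C@H]2CC[C@@](C)(Br)[C@H](O)C2)CC[C@H]1Br
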